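**Retrosynthetic overview**

1. Target 16 is a 3,3''-biflavanone: a (2S,3R) 4'-O-methylnaringenin unit (unprimed locants) joined through C3–C3'' to a (2''R,3''S) naringenin unit; the last step is global O-debenzylation of 15.
2. Key disconnection (step 8): the C3''–C4'' bond. The pyranone ring O1''–C2''–C3''–C4''–C4a''–C8a'' is made by one-carbon ring expansion of the five-membered furanone ring O1''–C2''–C4''–C4a''–C8a'' of enone 12; C3'' enters from its exocyclic position on C2'' by a radical 1,2-acyl shift (3-exo attack, then β-scission), and acid then equilibrates C3 and C3''.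
3. Enabling feature: the 1,4-diketone C4(=O)–C3–C3''–C4''(=O) makes C3'' the β-carbon of a C3=C3''–C4=O enone on the intact chromanone ring, hence a radical site next to C2''; C2'' carries both the ring oxygen O1'' and the aryl ring, so the radical left at C2'' after the shift is tertiary, benzylic and α-oxygenated.
4. 12 comes from chloromethylidene flavanone 7 and 2-arylbenzofuran-3(2H)-one 11 by asymmetric vinylic substitution (C2''–C3'' bond, quaternary C2''). 7 comes from chromone 3 by asymmetric conjugate arylation (C2), formylation and chlorination; 11 comes from deoxybenzoin 8 by benzylation and bromination/O-alkylation.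
5. Order of ring formation: pyranone of the methoxyphenyl unit (step 1), furanone of the second unit (step 6), its expansion to the second pyranone (step 8).

Key step: step 8

Remark (locants): unprimed locants belong to the unit with the 4-methoxyphenyl group, doubly primed locants to the unit with the 4-hydroxyphenyl group; in 11 to 14 these carbons keep their target locants (C2'' = C2 of the benzofuranone, C4'' = its carbonyl carbon, C3'' = the exocyclic carbon on C2'').

Remark (assumption): the ligand of step 2 and the ammonium salt of step 7 are named in the form expected, by analogy with related substrates, to give the configurations drawn; should the facial sense of either catalyst, or the sense of the chirality relay in step 8, prove opposite, the mirror-image ligand or the pseudo-enantiomeric cinchoninium salt is used.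

Step 1
Reactants: 1 1-[2,4-bis(benzyloxy)-6-hydroxyphenyl]ethan-1-one
Product: 3 5,7-bis(benzyloxy)-4H-chromen-4-one, via enaminone 2 (not isolated)
Conditions: Me2NCH(OMe)2, PhMe, 100 °C; then AcOH, 100 °C
Reagents that add atoms: N,N-dimethylformamide dimethyl acetal COC(OC)N(C)C
Why: Condensation of the methyl ketone with the formamide acetal gives enaminone 2, and acid-promoted conjugate addition of the ortho phenol with loss of Me2NH (6-endo-trig closure) gives the chromone, the standard enaminone route to 3-unsubstituted chromones, in which no stereocentre is formed.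

Step 2
Reactants: 3 5,7-bis(benzyloxy)-4H-chromen-4-one; 4 (4-methoxyphenyl)boronic acid
Product: 5 (2S)-5,7-bis(benzyloxy)-2-(4-methoxyphenyl)-2,3-dihydro-4H-chromen-4-one
Conditions: Pd(OCOCF3)2 (5 mol %), (R)-4-tert-butyl-2-(pyridin-2-yl)-4,5-dihydro-1,3-oxazole (6 mol %), NH4PF6 (30 mol %), H2O (5 equiv), ClCH2CH2Cl, 60 °C
Reagents that add atoms: none
Why: Asymmetric conjugate addition of an arylboronic acid to a chromone, catalysed by a cationic divalent palladium pyridine-oxazoline complex, in which the aryl group is delivered to one enantioface of C2=C3 under control of the chiral ligand (C2 should be set as S) and water protonates the palladium enolate.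

Step 3
Reactants: 5 (2S)-5,7-bis(benzyloxy)-2-(4-methoxyphenyl)-2,3-dihydro-4H-chromen-4-one
Product: 6 (2R,3Z)-5,7-bis(benzyloxy)-3-(hydroxymethylidene)-2-(4-methoxyphenyl)-2,3-dihydro-4H-chromen-4-one (C2 arranged in space as in 5; the descriptor changes because C3 is now sp2)
Conditions: LiN(SiMe3)2, THF, −78 °C; HCO2CH2CF3, −78 °C; then 1 M HCl (aq)
Reagents that add atoms: 2,2,2-trifluoroethyl formate O=COCC(F)(F)F
Why: Crossed Claisen condensation (C-formylation) of the kinetic lithium enolate with a reactive formate ester, in which formylation at −78 °C should be faster than β-elimination of the ring phenoxide from the enolate, so that C2 keeps its configuration and the product rests as the chelated Z enol.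

Step 4
Reactants: 6 (2R,3Z)-5,7-bis(benzyloxy)-3-(hydroxymethylidene)-2-(4-methoxyphenyl)-2,3-dihydro-4H-chromen-4-one
Product: 7 (2R,3E)-5,7-bis(benzyloxy)-3-(chloromethylidene)-2-(4-methoxyphenyl)-2,3-dihydro-4H-chromen-4-one
Conditions: (COCl)2, HCONMe2 (cat.), CH2Cl2, 0 °C
Reagents that add atoms: oxalyl chloride O=C(Cl)C(=O)Cl
Why: Chlorodehydroxylation of a hydroxymethylene ketone by O-acylation and addition–elimination of chloride (vinylogous acid to vinylogous acid chloride), in which the chlorine should settle anti to the carbonyl group (E) and the sp3 centre C2 is not touched.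

Step 5
Reactants: 8 2-(4-hydroxyphenyl)-1-(2,4,6-trihydroxyphenyl)ethan-1-one
Product: 9 1-[2,4-bis(benzyloxy)-6-hydroxyphenyl]-2-[4-(benzyloxy)phenyl]ethan-1-one
Conditions: BnBr (3.1 equiv), K2CO3, DMF, rt
Reagents that add atoms: benzyl bromide BrCc1ccccc1
Why: Williamson etherification that spares the phenol hydrogen-bonded to the ketone, the usual selectivity with polyhydroxyaryl ketones, so that one ortho hydroxyl stays free for the ring closure of step 6.

Step 6
Reactants: 9 1-[2,4-bis(benzyloxy)-6-hydroxyphenyl]-2-[4-(benzyloxy)phenyl]ethan-1-one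
Product: 11 4,6-bis(benzyloxy)-2-[4-(benzyloxy)phenyl]-1-benzofuran-3(2H)-one (racemic), via bromo ketone 10 (not isolated)
Conditions: PhNMe3Br3, THF, 0 °C; then NaOAc, EtOH, 60 °C (argon)
Reagents that add atoms: none
Why: α-Bromination of the benzylic ketone through its enol followed by intramolecular Williamson etherification (5-exo-tet attack of the ortho phenoxide on the benzylic bromide) gives the 2-arylbenzofuran-3(2H)-one, whose C2 is enolisable so that the compound is used as the racemate.

Step 7
Reactants: 7 (2R,3E)-5,7-bis(benzyloxy)-3-(chloromethylidene)-2-(4-methoxyphenyl)-2,3-dihydro-4H-chromen-4-one; 11 4,6-bis(benzyloxy)-2-[4-(benzyloxy)phenyl]-1-benzofuran-3(2H)-one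
Product: 12 (2R,3E)-5,7-bis(benzyloxy)-3-({(2R)-4,6-bis(benzyloxy)-2-[4-(benzyloxy)phenyl]-3-oxo-2,3-dihydro-1-benzofuran-2-yl}methylidene)-2-(4-methoxyphenyl)-2,3-dihydro-4H-chromen-4-one
Conditions: N-(9-anthracenylmethyl)-O-allylcinchonidinium bromide (10 mol %), Cs2CO3, PhMe/CHCl3 (7:3), −30 °C (argon)
Reagents that add atoms: none
Why: Asymmetric nucleophilic vinylic substitution (conjugate addition–elimination) under chiral phase-transfer catalysis, in which the soft 3-oxidobenzofuran attacks through C2 and not through oxygen, the chiral ammonium ion pair shields one face of the enolate and should set the quaternary centre as R, and the alkene geometry of 7 is retained.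

Step 8
Reactants: 12 (2R,3E)-5,7-bis(benzyloxy)-3-({(2R)-4,6-bis(benzyloxy)-2-[4-(benzyloxy)phenyl]-3-oxo-2,3-dihydro-1-benzofuran-2-yl}methylidene)-2-(4-methoxyphenyl)-2,3-dihydro-4H-chromen-4-one
Product: 15 (2S,3R)-5,7-bis(benzyloxy)-3-{(2R,3S)-5,7-bis(benzyloxy)-2-[4-(benzyloxy)phenyl]-4-oxo-3,4-dihydro-2H-chromen-3-yl}-2-(4-methoxyphenyl)-2,3-dihydro-4H-chromen-4-one, via tin enolate 13 (not isolated), via 3''-epimeric ketone 14 (not isolated)
Conditions: Bu3SnH (1.3 equiv, syringe pump), azobis(isobutyronitrile) (0.2 equiv), PhH, 80 °C; then HCl (1.25 M in MeOH), 40 °C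
Reagents that add atoms: none
Why: Proposed new method: Bu3Sn• adds reversibly to the oxygen of the C3=C3''–C4=O enone of 12 to give an allylic O-stannyl ketyl radical with spin at C3'', which attacks the neighbouring furanone carbonyl C4'' (3-exo-trig); the cyclopropyloxy radical then breaks its C2''–C4'' bond (net 1,2-acyl shift), which turns the five-membered furanone into the six-membered pyranone and leaves a tertiary C2'' radical stabilised by the aryl ring and by O1'' that takes hydrogen from Bu3SnH to give tin enolate 13, and HCl in MeOH finally protonates 13 and equilibrates the two enolisable centres. The closest known reaction types are the Dowd–Beckwith one-carbon ring expansion of α-(halomethyl) ketones and the β-carbon radical cyclisations of enones through allylic O-stannyl ketyl radicals; their combination on an enone is what is new. The only ring closed is the transient cyclopropane (3-exo-trig onto C=O), and the pyranone arises from it by scission of the bond shared by the three- and five-membered rings. C3'' is first set by transfer of chirality from the quaternary C2'': the C2''–C4'' bond must stand perpendicular to the allyl plane, and allylic 1,3-strain should turn the ring oxygen O1'' and not the aryl group towards C3, so that the acyl group reaches one face only (3''R in 13). C2'' is set by hydrogen transfer anti to the large pseudoaxial C3'' substituent (2''R, 2'',3''-cis in 13 and 14), and acid-catalysed enolisation then places the C3 and C3'' substituents trans to their aryl neighbours under thermodynamic control (3R, 3''S), while the non-enolisable C2 and C2'' are kept. The step needs the acyl shift to outrun hydrogen transfer to C3'', a 1,2-aryl shift and C2''–O1'' scission of a furanone ketyl: slow addition of the stannane, the higher rate of 3-exo attack on C=O than of ipso attack on an arene, the relief of a congested quaternary centre in a five-membered ring, and the planar furanone, which holds the C2''–O1'' bond orthogonal to the ketyl π system, should secure this.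

Step 9
Reactants: 15 (2S,3R)-5,7-bis(benzyloxy)-3-{(2R,3S)-5,7-bis(benzyloxy)-2-[4-(benzyloxy)phenyl]-4-oxo-3,4-dihydro-2H-chromen-3-yl}-2-(4-methoxyphenyl)-2,3-dihydro-4H-chromen-4-one
Product: 16 (2S,3R)-5,7-dihydroxy-3-[(2R,3S)-5,7-dihydroxy-2-(4-hydroxyphenyl)-4-oxo-3,4-dihydro-2H-chromen-3-yl]-2-(4-methoxyphenyl)-2,3-dihydro-4H-chromen-4-one (CNP0196568.3)
Conditions: H2 (1 atm), Pd(OH)2/C, EtOAc/MeOH, rt
Reagents that add atoms: none
Why: Hydrogenolysis of the five benzyl ethers under neutral conditions, which should leave the aryl methyl ether, the two ketones and all four stereocentres untouched.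

**Compound list**

1 | 1-[2,4-bis(benzyloxy)-6-hydroxyphenyl]ethan-1-one | CC(=O)c1c(O)cc(OCc2ccccc2)cc1OCc1ccccc1 | starting material
2 | (E)-1-[2,4-bis(benzyloxy)-6-hydroxyphenyl]-3-(dimethylamino)prop-2-en-1-one | CN(C)/C=C/C(=O)c1c(O)cc(OCc2ccccc2)cc1OCc1ccccc1 | intermediate
3 | 5,7-bis(benzyloxy)-4H-chromen-4-one | O=c1ccoc2cc(OCc3ccccc3)cc(OCc3ccccc3)c12 | intermediate
4 | (4-methoxyphenyl)boronic acid | COc1ccc(B(O)O)cc1 | starting material
5 | (2S)-5,7-bis(benzyloxy)-2-(4-methoxyphenyl)-2,3-dihydro-4H-chromen-4-one | COc1ccc([C@H]2Oc3cc(OCc4ccccc4)cc(OCc4ccccc4)c3C(=O)C2)cc1 | intermediate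
6 | (2R,3Z)-5,7-bis(benzyloxy)-3-(hydroxymethylidene)-2-(4-methoxyphenyl)-2,3-dihydro-4H-chromen-4-one | COc1ccc([C@H]2Oc3cc(OCc4ccccc4)cc(OCc4ccccc4)c3C(=O)/C2=C\O)cc1 | intermediate
7 | (2R,3E)-5,7-bis(benzyloxy)-3-(chloromethylidene)-2-(4-methoxyphenyl)-2,3-dihydro-4H-chromen-4-one | COc1ccc([C@H]2Oc3cc(OCc4ccccc4)cc(OCc4ccccc4)c3C(=O)/C2=C/Cl)cc1 | intermediate
8 | 2-(4-hydroxyphenyl)-1-(2,4,6-trihydroxyphenyl)ethan-1-one | O=C(Cc1ccc(O)cc1)c1c(O)cc(O)cc1O | starting material
9 | 1-[2,4-bis(benzyloxy)-6-hydroxyphenyl]-2-[4-(benzyloxy)phenyl]ethan-1-one | O=C(Cc1ccc(OCc2ccccc2)cc1)c1c(O)cc(OCc2ccccc2)cc1OCc1ccccc1 | intermediate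
10 | 1-[2,4-bis(benzyloxy)-6-hydroxyphenyl]-2-[4-(benzyloxy)phenyl]-2-bromoethan-1-one (racemic) | O=C(C(Br)c1ccc(OCc2ccccc2)cc1)c1c(O)cc(OCc2ccccc2)cc1OCc1ccccc1 | intermediate
11 | 4,6-bis(benzyloxy)-2-[4-(benzyloxy)phenyl]-1-benzofuran-3(2H)-one (racemic, enolisable at C2) | O=C1C(c2ccc(OCc3ccccc3)cc2)Oc2cc(OCc3ccccc3)cc(OCc3ccccc3)c12 | intermediate
12 | (2R,3E)-5,7-bis(benzyloxy)-3-({(2R)-4,6-bis(benzyloxy)-2-[4-(benzyloxy)phenyl]-3-oxo-2,3-dihydro-1-benzofuran-2-yl}methylidene)-2-(4-methoxyphenyl)-2,3-dihydro-4H-chromen-4-one | COc1ccc([C@H]2Oc3cc(OCc4ccccc4)cc(OCc4ccccc4)c3C(=O)/C2=C/[C@]2(c3ccc(OCc4ccccc4)cc3)Oc3cc(OCc4ccccc4)cc(OCc4ccccc4)c3C2=O)cc1 | intermediate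
13 | (2R,3R)-5,7-bis(benzyloxy)-2-[4-(benzyloxy)phenyl]-3-{(2R)-5,7-bis(benzyloxy)-2-(4-methoxyphenyl)-4-[(tributylstannyl)oxy]-2H-chromen-3-yl}-2,3-dihydro-4H-chromen-4-one (tin enolate) | COc1ccc([C@H]2Oc3cc(OCc4ccccc4)cc(OCc4ccccc4)c3C(O[Sn](CCCC)(CCCC)CCCC)=C2[C@H]2C(=O)c3c(OCc4ccccc4)cc(OCc4ccccc4)cc3O[C@H]2c2ccc(OCc4ccccc4)cc2)cc1 | intermediate
14 | (2S,3R)-5,7-bis(benzyloxy)-3-{(2R,3R)-5,7-bis(benzyloxy)-2-[4-(benzyloxy)phenyl]-4-oxo-3,4-dihydro-2H-chromen-3-yl}-2-(4-methoxyphenyl)-2,3-dihydro-4H-chromen-4-one (2'',3''-cis, 3''-epimer of 15) | COc1ccc([C@H]2Oc3cc(OCc4ccccc4)cc(OCc4ccccc4)c3C(=O)[C@@H]2[C@H]2C(=O)c3c(OCc4ccccc4)cc(OCc4ccccc4)cc3O[C@H]2c2ccc(OCc4ccccc4)cc2)cc1 | intermediate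
15 | (2S,3R)-5,7-bis(benzyloxy)-3-{(2R,3S)-5,7-bis(benzyloxy)-2-[4-(benzyloxy)phenyl]-4-oxo-3,4-dihydro-2H-chromen-3-yl}-2-(4-methoxyphenyl)-2,3-dihydro-4H-chromen-4-one | COc1ccc([C@H]2Oc3cc(OCc4ccccc4)cc(OCc4ccccc4)c3C(=O)[C@@H]2[C@@H]2C(=O)c3c(OCc4ccccc4)cc(OCc4ccccc4)cc3O[C@H]2c2ccc(OCc4ccccc4)cc2)cc1 | intermediate
16 | (2S,3R)-5,7-dihydroxy-3-[(2R,3S)-5,7-dihydroxy-2-(4-hydroxyphenyl)-4-oxo-3,4-dihydro-2H-chromen-3-yl]-2-(4-methoxyphenyl)-2,3-dihydro-4H-chromen-4-one | COc1ccc([C@H]2Oc3cc(O)cc(O)c3C(=O)[C@@H]2[C@@H]2C(=O)c3c(O)cc(O)cc3O[C@H]2c2ccc(O)cc2)cc1 | target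

**Step count and risks**

Total step count: 9. Longest linear sequence: 7 steps (steps 1, 2, 3, 4, 7, 8, 9); the benzofuranone branch (steps 5, 6) joins at step 7.

Steps most likely to fail:

- **Step 8.** What may go wrong:
  - hydrogen transfer from Bu3SnH to the allylic O-stannyl ketyl radical before the acyl shift (plain 1,4-reduction);
  - a shift that stays reversible because the starting radical is itself delocalised;
  - leakage in the relay of configuration from the quaternary centre to C3'' and C2'';
  - β-elimination of the ring phenoxide from the tin enolate with loss of C2;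
  - Paal–Knorr cyclodehydration of the 1,4-diketone if the acid treatment is prolonged.

  The fallback uses known chemistry and sets out from 12. Conjugate addition of benzeneselenol (PhSeH, Et3N (cat.), CH2Cl2, 0 °C) should give the β-(phenylselanyl) ketone F1. Bu3SnH and azobis(isobutyronitrile) in benzene at 80 °C then abstract the phenylselanyl group and give a localised secondary radical at C3''. For this radical the Dowd–Beckwith 1,2-acyl shift to the benzylic, α-oxygenated C2'' radical is strongly downhill, and no tin enolate is formed. Hydrogen transfer should give ketone 14 (with its C3 epimer), where the fallback comes back to the route; the acid treatment of step 8 converts it into 15.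

- **Step 7.** What may go wrong:
  - O-alkylation of the ambident 3-oxidobenzofuran;
  - incomplete facial control at the quaternary centre;
  - base-induced isomerisation of 7 or 12 to a 3-substituted flavone with loss of C2;
  - autoxidation of 11 at C2.

  The fallback sets out from 11 and 5 and forms the C3=C3'' bond instead of the C2''–C3'' bond. Aldol reaction of 11 with aqueous formaldehyde (K2CO3, THF) should give the racemic hydroxymethyl compound F2, and Dess–Martin periodinane the non-enolisable aldehyde F3. The kinetic lithium enolate of 5 (LiN(SiMe3)2, THF, −78 °C) adds to F3 to give the aldol adduct F4, and MsCl/Et3N (CH2Cl2, 0 °C) dehydrates it. This gives 12 together with its quaternary-centre epimer F5, which is removed by chromatography; the fallback comes back to the route at 12.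

- **Step 2.** What may go wrong:
  - slow carbopalladation of the electron-rich chromone, so that protodeboronation and homocoupling consume 4;
  - insufficient enantioface discrimination.

  The fallback sets out from 1. Claisen–Schmidt condensation with 4-methoxybenzaldehyde (KOH, EtOH) should give the chalcone F6. Oxa-Michael cyclisation (NaOAc, EtOH, reflux) gives the racemic flavanone, that is 5 together with its enantiomer F7. Preparative chromatography on a chiral stationary phase delivers 5, where the fallback comes back to the route.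

**Further compounds**

F1 | step 8 | 5,7-bis(benzyloxy)-3-[{4,6-bis(benzyloxy)-2-[4-(benzyloxy)phenyl]-3-oxo-2,3-dihydro-1-benzofuran-2-yl}(phenylselanyl)methyl]-2-(4-methoxyphenyl)-2,3-dihydro-4H-chromen-4-one (C2 and the quaternary carbon arranged as in 12; mixture at C3 and at the selenium-bearing carbon) | COc1ccc([C@H]2Oc3cc(OCc4ccccc4)cc(OCc4ccccc4)c3C(=O)C2C([Se]c2ccccc2)[C@]2(c3ccc(OCc4ccccc4)cc3)Oc3cc(OCc4ccccc4)cc(OCc4ccccc4)c3C2=O)cc1
F2 | step 7 | 4,6-bis(benzyloxy)-2-[4-(benzyloxy)phenyl]-2-(hydroxymethyl)-1-benzofuran-3(2H)-one (racemic) | OCC1(c2ccc(OCc3ccccc3)cc2)Oc2cc(OCc3ccccc3)cc(OCc3ccccc3)c2C1=O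
F3 | step 7 | 4,6-bis(benzyloxy)-2-[4-(benzyloxy)phenyl]-3-oxo-2,3-dihydro-1-benzofuran-2-carbaldehyde (racemic) | O=CC1(c2ccc(OCc3ccccc3)cc2)Oc2cc(OCc3ccccc3)cc(OCc3ccccc3)c2C1=O
F4 | step 7 | 5,7-bis(benzyloxy)-3-[{4,6-bis(benzyloxy)-2-[4-(benzyloxy)phenyl]-3-oxo-2,3-dihydro-1-benzofuran-2-yl}(hydroxy)methyl]-2-(4-methoxyphenyl)-2,3-dihydro-4H-chromen-4-one (C2 as in 5; mixture at the other centres) | COc1ccc([C@H]2Oc3cc(OCc4ccccc4)cc(OCc4ccccc4)c3C(=O)C2C(O)C2(c3ccc(OCc4ccccc4)cc3)Oc3cc(OCc4ccccc4)cc(OCc4ccccc4)c3C2=O)cc1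
F5 | step 7 | (2R,3E)-5,7-bis(benzyloxy)-3-({(2S)-4,6-bis(benzyloxy)-2-[4-(benzyloxy)phenyl]-3-oxo-2,3-dihydro-1-benzofuran-2-yl}methylidene)-2-(4-methoxyphenyl)-2,3-dihydro-4H-chromen-4-one (quaternary-centre epimer of 12) | COc1ccc([C@H]2Oc3cc(OCc4ccccc4)cc(OCc4ccccc4)c3C(=O)/C2=C/[C@@]2(c3ccc(OCc4ccccc4)cc3)Oc3cc(OCc4ccccc4)cc(OCc4ccccc4)c3C2=O)cc1
F6 | step 2 | (E)-1-[2,4-bis(benzyloxy)-6-hydroxyphenyl]-3-(4-methoxyphenyl)prop-2-en-1-one | COc1ccc(/C=C/C(=O)c2c(O)cc(OCc3ccccc3)cc2OCc2ccccc2)cc1
F7 | step 2 | (2R)-5,7-bis(benzyloxy)-2-(4-methoxyphenyl)-2,3-dihydro-4H-chromen-4-one (enantiomer of 5) | COc1ccc([C@@H]2Oc3cc(OCc4ccccc4)cc(OCc4ccccc4)c3C(=O)C2)cc1
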